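Retrosynthetic cuts (outside in): the Cα=Cβ bond of the chalcone arm; the ring A aryl–C(=O) bond; the acetyl–ring B bond; the C3–ring B bond, with ring B traced back to cyclohexane-1,3-dione; last, C4–C5 and C1–C6 of ring C, which leaves a 2-pyrone and a styrene.
Enabling feature: in ring C (C1 methyl-bearing alkene carbon, C2 alkene CH, C3 with ring B, C4 with the ring A ketone, C5 with ring D, C6 CH2) the C4 carbonyl carbon and the C1 methyl group stand 1,4 to each other, like C2(=O) and the 6-methyl group of a 2-pyrone, and C5–C6 with ring D is a styrene.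
Forward order: ring C is closed first as a lactone-bridged bicycle; the bridge is opened to a Weinreb amide and a tertiary allylic carbonate; the dione is attached at C3 and aromatised to ring B; ring B is iodinated and given a masked acetyl group; ring A is joined as an aryllithium; the chalcone arm is closed last.
Stereochemistry: C4/C5 trans from the endo cycloaddition; C3 cis to C4 by double inversion in the palladium-catalysed alkylation, because the C1–O bond and the C4 carbonyl group lie on one face; absolute configuration by resolution of the racemic bromolactone on a chiral phase.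
Protection: all phenols are carried as tert-butyldimethylsilyl ethers (TBS; TBSO = t-BuMe2SiO) and freed by fluoride, because the cis,trans arrangement of ring B, the C4 ketone and ring D is expected to close to ketals and cyclic ethers in acid.

Key step: step 4

Remark: bromination–dehydrobromination of 6-methyl-2-pyrone is assumed to follow the parent 2-pyrone and to place bromine at C3; a 5-bromo isomer, if formed, would be removed by chromatography.

Step 1
Reactants: 1 6-methyl-2H-pyran-2-one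
Product: 3 3-bromo-6-methyl-2H-pyran-2-one, via 3,6-dibromo adduct 2 (not isolated)
Conditions: Br2, CH2Cl2, 0 °C to rt; then Et3N, 0 °C to rt
Reagents that add atoms: bromine, BrBr
Why: Bromine adds 1,4 across the pyrone diene and Et3N then removes HBr from the adduct (halogenation–dehydrobromination), which should leave the bromine at C3 next to the lactone carbonyl as in the parent 2-pyrone.

Step 2
Reactants: 4 2,4-dihydroxybenzaldehyde
Product: 5 2,4-bis(TBSO)benzaldehyde
Conditions: t-BuMe2SiCl, imidazole, DMF, rt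
Reagents that add atoms: tert-butyldimethylsilyl chloride, CC(C)(C)[Si](C)(C)Cl
Why: Silyl ether formation with t-BuMe2SiCl and imidazole masks both phenols with a group that tolerates heat, radicals, organometallic reagents and zerovalent palladium and that fluoride removes at the end.

Step 3
Reactants: 5 2,4-bis(TBSO)benzaldehyde
Product: 6 1-ethenyl-2,4-bis(TBSO)benzene (ring D styrene)
Conditions: Ph3PCH3Br, n-BuLi, THF, 0 °C to rt
Reagents that add atoms: methyltriphenylphosphonium bromide, C[P+](c1ccccc1)(c1ccccc1)c1ccccc1.[Br-]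
Why: Wittig methylenation converts the aldehyde into the electron-rich styrene that serves as the dienophile.

Step 4
Reactants: 3 3-bromo-6-methyl-2H-pyran-2-one; 6 1-ethenyl-2,4-bis(TBSO)benzene
Product: 7 rac-(1S,4R,5R)-5-[2,4-bis(TBSO)phenyl]-4-bromo-1-methyl-2-oxabicyclo[2.2.2]oct-7-en-3-one (endo adduct)
Conditions: toluene, BHT (cat), 95 °C, sealed tube, 3–4 d
Reagents that add atoms: none
Why: The pyrone reacts through its C3=C4–C5=C6 diene in a concerted, asynchronous, suprafacial [4+2] cycloaddition in which the nucleophilic CH2 terminus of the styrene bonds to the electrophilic methyl-bearing C6 (the C1–C6 bond of ring C) and the benzylic carbon bonds to the brominated C3 (the C4–C5 bond). The closest known reaction type is the thermal Diels–Alder reaction of 3-bromo- and 3,5-dibromo-2-pyrones with styrenes, which gives isolable 5-aryl bridged lactones with the same regiochemistry. Ring C is closed by this intermolecular [4+2] annulation and, because the lactone bridge is kept, it appears as a 2-oxabicyclo[2.2.2]oct-7-en-3-one whose atoms C1, C4, C5 and C6 are those of ring C (C7 and C8 become C2 and C3). The bridgehead centres C1 and C4 are fixed relative to each other by the bicycle, and C5 is set by the endo transition state (secondary overlap of the aryl group with the pyrone π system), which puts ring D syn to the new alkene bridge and therefore anti to the lactone bridge, that is trans to the future C4 carbonyl group. No absolute control is exerted, so 7 is racemic and is resolved in step 5. The step needs regioselectivity, which the polarisation of the bromopyrone and of the electron-rich styrene secures, endo selectivity, which the aryl group secures, and retention of CO2, which the moderate temperature secures.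

Step 5
Reactants: 7 rac-endo bromolactone
Product: 8 (1S,4R,5R)-5-[2,4-bis(TBSO)phenyl]-4-bromo-1-methyl-2-oxabicyclo[2.2.2]oct-7-en-3-one
Conditions: preparative SFC on a chiral stationary phase [amylose tris(3,5-dimethylphenylcarbamate)], CO2/i-PrOH
Reagents that add atoms: none
Why: Chromatographic resolution on a chiral stationary phase separates the enantiomers of the rigid bromolactone, and the bromine atom allows the (1S,4R,5R) enantiomer to be identified by anomalous-dispersion X-ray crystallography before it is carried on.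

Step 6
Reactants: 8 (1S,4R,5R)-bromolactone
Product: 9 (1S,4S,5S)-5-[2,4-bis(TBSO)phenyl]-1-methyl-2-oxabicyclo[2.2.2]oct-7-en-3-one
Conditions: Bu3SnH, AIBN (cat), benzene, 80 °C
Reagents that add atoms: none
Why: Radical chain dehalogenation with Bu3SnH replaces the bridgehead bromine by hydrogen through a pyramidal bridgehead radical, so that C4 cannot invert and no stereocentre is disturbed.

Step 7
Reactants: 9 (1S,4S,5S)-lactone
Product: 10 (1S,4S,6S)-6-[2,4-bis(TBSO)phenyl]-4-hydroxy-N-methoxy-N,4-dimethylcyclohex-2-ene-1-carboxamide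
Conditions: MeNHOMe·HCl, i-PrMgCl, THF, −20 to 0 °C
Reagents that add atoms: N,O-dimethylhydroxylamine hydrochloride, CNOC.Cl
Why: Aminolysis of the strained bridged lactone with the magnesium amide of N,O-dimethylhydroxylamine (Weinreb amide formation) cleaves only the acyl–oxygen bond, so the three stereocentres are kept, the future ketone carbon becomes an acyl donor, and the carboxylate that would let a π-allyl palladium intermediate lose CO2 is removed.

Step 8
Reactants: 10 hydroxy Weinreb amide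
Product: 11 (1S,4S,5S)-5-[2,4-bis(TBSO)phenyl]-4-[methoxy(methyl)carbamoyl]-1-methylcyclohex-2-en-1-yl methyl carbonate
Conditions: LiN(SiMe3)2, ClCO2Me, THF, −78 to 0 °C
Reagents that add atoms: methyl chloroformate, COC(=O)Cl
Why: O-Acylation of the lithium alkoxide of the tertiary allylic alcohol with methyl chloroformate (carbonate formation) turns the C1 oxygen, which still sits on the face of the C4 carbonyl group, into a leaving group for palladium.

Step 9
Reactants: 11 allylic methyl carbonate; 12 cyclohexane-1,3-dione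
Product: 13 (1R,2S,6S)-6-[2,4-bis(TBSO)phenyl]-2-(2-hydroxy-6-oxocyclohex-1-en-1-yl)-N-methoxy-N,4-dimethylcyclohex-3-ene-1-carboxamide
Conditions: Pd(PPh3)4 (5 mol %), THF, rt to 40 °C
Reagents that add atoms: none
Why: Tsuji–Trost allylic alkylation: zerovalent palladium ionises the tertiary allylic carbonate with inversion, the methoxide set free deprotonates the dione, and the soft enolate attacks the less substituted allyl terminus C3 anti to palladium, so that double inversion places the new C3 substituent cis to the C4 amide while the alkene moves to C1=C2.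

Step 10
Reactants: 13 dione Weinreb amide
Product: 16 (1R,2S,6S)-6-[2,4-bis(TBSO)phenyl]-2-(2,6-dihydroxyphenyl)-N-methoxy-N,4-dimethylcyclohex-3-ene-1-carboxamide, via bis(trimethylsilyloxy) diene 14 (not isolated), via bis(trimethylsilyl) aryl ether 15 (not isolated)
Conditions: Me3SiOTf, Et3N, CH2Cl2, 0 °C; solvent exchange to pentane, filtration; DDQ, 2,4,6-collidine, CH2Cl2, 0 °C; then MeOH, citric acid (cat), rt
Reagents that add atoms: none
Why: Soft enolisation gives the 1,3-bis(silyloxy)cyclohexa-1,3-diene, DDQ abstracts hydride from its CH2–CH2 unit (oxidative aromatisation) and methanolysis of the labile Me3Si aryl ethers frees the resorcinol of ring B while the t-BuMe2Si ethers of ring D stay in place.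

Step 11
Reactants: 16 resorcinol Weinreb amide
Product: 17 (1R,2S,6S)-6-[2,4-bis(TBSO)phenyl]-2-(2,6-dihydroxy-3-iodophenyl)-N-methoxy-N,4-dimethylcyclohex-3-ene-1-carboxamide
Conditions: I2 (1.0 equiv), NaHCO3, THF/H2O, 0 °C
Reagents that add atoms: iodine, [I][I]
Why: Electrophilic aromatic iodination of the resorcinol monoanion is far faster than iodination of the silylated ring D or addition to the alkene, and the two open activated positions of ring B (each ortho to one hydroxyl group and para to the other) are equivalent, so one mono-iodide should form with one equivalent of iodine.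

Step 12
Reactants: 17 iodoresorcinol
Product: 18 (1R,2S,6S)-2-[2,6-bis(TBSO)-3-iodophenyl]-6-[2,4-bis(TBSO)phenyl]-N-methoxy-N,4-dimethylcyclohex-3-ene-1-carboxamide
Conditions: t-BuMe2SiOTf, 2,6-lutidine, CH2Cl2, 0 °C to rt
Reagents that add atoms: tert-butyldimethylsilyl trifluoromethanesulfonate, CC(C)(C)[Si](C)(C)OS(=O)(=O)C(F)(F)F
Why: Silyl ether formation with the reactive silyl triflate protects the two hindered phenols of ring B before the organometallic steps.

Step 13
Reactants: 18 aryl iodide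
Product: 19 (1R,2S,6S)-2-[2,6-bis(TBSO)-3-(1-ethoxyethenyl)phenyl]-6-[2,4-bis(TBSO)phenyl]-N-methoxy-N,4-dimethylcyclohex-3-ene-1-carboxamide
Conditions: Bu3Sn[C(OEt)=CH2], PdCl2(PPh3)2 (5 mol %), toluene, 100 °C; chromatography on Et3N-deactivated silica
Reagents that add atoms: tributyl(1-ethoxyvinyl)stannane, CCCC[Sn](CCCC)(CCCC)C(=C)OCC
Why: Stille coupling of the aryl iodide with the 1-ethoxyvinyl stannane installs a masked acetyl group that is inert towards the aryllithium reagent of step 17.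

Step 14
Reactants: 20 5-bromobenzene-1,3-diol
Product: 21 5-bromo-2-iodobenzene-1,3-diol
Conditions: I2, NaHCO3, H2O/THF, 0 °C
Reagents that add atoms: iodine, [I][I]
Why: Electrophilic iodination of the resorcinol monoanion in water is known to take place between the two hydroxyl groups, and the bromine atom additionally hinders the other two positions.

Step 15
Reactants: 21 5-bromo-2-iodobenzene-1,3-diol
Product: 22 5-bromo-2-iodo-1,3-bis(TBSO)benzene
Conditions: t-BuMe2SiCl, imidazole, DMF, rt to 40 °C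
Reagents that add atoms: tert-butyldimethylsilyl chloride, CC(C)(C)[Si](C)(C)Cl
Why: Silyl ether formation protects both phenols for the organometallic steps that follow.

Step 16
Reactants: 22 5-bromo-2-iodo-1,3-bis(TBSO)benzene
Product: 24 5-bromo-2-(3-methylbut-2-en-1-yl)-1,3-bis(TBSO)benzene, via arylmagnesium chloride 23 (not isolated)
Conditions: i-PrMgCl·LiCl, THF, −40 °C; then CuI (10 mol %), prenyl bromide, −40 to 0 °C
Reagents that add atoms: 1-bromo-3-methylbut-2-ene, CC(C)=CCBr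
Why: Iodine–magnesium exchange takes place at the C–I bond and leaves the C–Br bond, and CuI-catalysed allylic substitution of prenyl bromide at its primary carbon (SN2) by the hindered aryl Grignard reagent at low temperature gives the linear prenyl arene.

Step 17
Reactants: 19 enol ether Weinreb amide; 24 ring A aryl bromide
Product: 28 {(1R,2S,6S)-2-[3-acetyl-2,6-bis(TBSO)phenyl]-6-[2,4-bis(TBSO)phenyl]-4-methylcyclohex-3-en-1-yl}[3,5-bis(TBSO)-4-(3-methylbut-2-en-1-yl)phenyl]methanone, via aryllithium 25 (not isolated), via lithium hemiaminal adduct 26 (not isolated), via enol ether ketone 27 (not isolated)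
Conditions: 24, n-BuLi, THF, −78 °C; add 19, −78 to 0 °C; aq NH4Cl; then 0.5 M HCl, THF, 0 °C
Reagents that add atoms: water, O
Why: Bromine–lithium exchange gives the ring A aryllithium, which adds once to the Weinreb amide because the chelated tetrahedral adduct persists until work-up (Weinreb ketone synthesis), and dilute acid then hydrolyses the enol ether to the methyl ketone, while C4 is not epimerised because the ketone is released only after the base has been quenched.

Step 18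
Reactants: 28 diketone; 5 2,4-bis(TBSO)benzaldehyde
Product: 32 (E)-1-{3-[(1S,5S,6R)-6-[3,5-bis(TBSO)-4-(3-methylbut-2-en-1-yl)benzoyl]-5-[2,4-bis(TBSO)phenyl]-3-methylcyclohex-2-en-1-yl]-2,4-bis(TBSO)phenyl}-3-[2,4-bis(TBSO)phenyl]prop-2-en-1-one, via lithium enolate 29 (not isolated), via lithium aldolate 30 (not isolated), via mesylate 31 (not isolated)
Conditions: LiN(SiMe3)2, THF, −78 °C; 5, −78 °C; then MeSO2Cl, Et3N, −78 °C to rt
Reagents that add atoms: none
Why: Directed aldol condensation: LiN(SiMe3)2 deprotonates the unhindered acetyl CH3 in preference to the congested C4–H, the enolate adds to the aldehyde, and mesylation of the aldolate followed by E1cB elimination gives the conjugated (E)-enone without the hydroxide that aryl silyl ethers would not survive.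

Step 19
Reactants: 32 octakis(TBS) ether
Product: 33 kuwanon J
Conditions: Bu4NF, AcOH, THF, 0 °C to rt
Reagents that add atoms: none
Why: Fluoride-mediated desilylation buffered with acetic acid frees all eight phenols without acid, under which the cis,trans array of ring B, the C4 ketone and ring D is expected to close to ketals and cyclic ethers, and no stereocentre is affected.

Compound list
1 | 6-methyl-2H-pyran-2-one | CC1=CC=CC(=O)O1 | starting material
2 | 3,6-dibromo-6-methyl-3,6-dihydro-2H-pyran-2-one (diastereomer mixture) | CC1(Br)C=CC(Br)C(=O)O1 | intermediate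
3 | 3-bromo-6-methyl-2H-pyran-2-one | CC1=CC=C(Br)C(=O)O1 | intermediate
4 | 2,4-dihydroxybenzaldehyde | O=Cc1ccc(O)cc1O | starting material
5 | 2,4-bis[(tert-butyldimethylsilyl)oxy]benzaldehyde | O=Cc1ccc(O[Si](C)(C)C(C)(C)C)cc1O[Si](C)(C)C(C)(C)C | intermediate
6 | 1-ethenyl-2,4-bis[(tert-butyldimethylsilyl)oxy]benzene | C=Cc1ccc(O[Si](C)(C)C(C)(C)C)cc1O[Si](C)(C)C(C)(C)C | intermediate
7 | rac-(1S,4R,5R)-5-[2,4-bis(TBSO)phenyl]-4-bromo-1-methyl-2-oxabicyclo[2.2.2]oct-7-en-3-one (endo; racemate, one enantiomer drawn) | C[C@]12C=C[C@](Br)(C(=O)O1)[C@@H](c3ccc(O[Si](C)(C)C(C)(C)C)cc3O[Si](C)(C)C(C)(C)C)C2 | intermediate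
8 | (1S,4R,5R)-5-[2,4-bis(TBSO)phenyl]-4-bromo-1-methyl-2-oxabicyclo[2.2.2]oct-7-en-3-one | C[C@]12C=C[C@](Br)(C(=O)O1)[C@@H](c3ccc(O[Si](C)(C)C(C)(C)C)cc3O[Si](C)(C)C(C)(C)C)C2 | intermediate
9 | (1S,4S,5S)-5-[2,4-bis(TBSO)phenyl]-1-methyl-2-oxabicyclo[2.2.2]oct-7-en-3-one | C[C@]12C=C[C@H](C(=O)O1)[C@@H](c3ccc(O[Si](C)(C)C(C)(C)C)cc3O[Si](C)(C)C(C)(C)C)C2 | intermediate
10 | (1S,4S,6S)-6-[2,4-bis(TBSO)phenyl]-4-hydroxy-N-methoxy-N,4-dimethylcyclohex-2-ene-1-carboxamide | C[C@@]1(O)C=C[C@H](C(=O)N(C)OC)[C@@H](c2ccc(O[Si](C)(C)C(C)(C)C)cc2O[Si](C)(C)C(C)(C)C)C1 | intermediate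
11 | (1S,4S,5S)-5-[2,4-bis(TBSO)phenyl]-4-[methoxy(methyl)carbamoyl]-1-methylcyclohex-2-en-1-yl methyl carbonate | C[C@@]1(OC(=O)OC)C=C[C@H](C(=O)N(C)OC)[C@@H](c2ccc(O[Si](C)(C)C(C)(C)C)cc2O[Si](C)(C)C(C)(C)C)C1 | intermediate
12 | cyclohexane-1,3-dione | O=C1CCCC(=O)C1 | starting material
13 | (1R,2S,6S)-6-[2,4-bis(TBSO)phenyl]-2-(2-hydroxy-6-oxocyclohex-1-en-1-yl)-N-methoxy-N,4-dimethylcyclohex-3-ene-1-carboxamide | CON(C)C(=O)[C@H]1[C@@H](C2=C(O)CCCC2=O)C=C(C)C[C@@H]1c3ccc(O[Si](C)(C)C(C)(C)C)cc3O[Si](C)(C)C(C)(C)C | intermediate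
14 | (1R,2S,6S)-6-[2,4-bis(TBSO)phenyl]-2-{2,6-bis[(trimethylsilyl)oxy]cyclohexa-1,5-dien-1-yl}-N-methoxy-N,4-dimethylcyclohex-3-ene-1-carboxamide | CON(C)C(=O)[C@H]1[C@@H](C2=C(O[Si](C)(C)C)CCC=C2O[Si](C)(C)C)C=C(C)C[C@@H]1c3ccc(O[Si](C)(C)C(C)(C)C)cc3O[Si](C)(C)C(C)(C)C | intermediate
15 | (1R,2S,6S)-6-[2,4-bis(TBSO)phenyl]-2-{2,6-bis[(trimethylsilyl)oxy]phenyl}-N-methoxy-N,4-dimethylcyclohex-3-ene-1-carboxamide | CON(C)C(=O)[C@H]1[C@@H](c2c(O[Si](C)(C)C)cccc2O[Si](C)(C)C)C=C(C)C[C@@H]1c3ccc(O[Si](C)(C)C(C)(C)C)cc3O[Si](C)(C)C(C)(C)C | intermediate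
16 | (1R,2S,6S)-6-[2,4-bis(TBSO)phenyl]-2-(2,6-dihydroxyphenyl)-N-methoxy-N,4-dimethylcyclohex-3-ene-1-carboxamide | CON(C)C(=O)[C@H]1[C@@H](c2c(O)cccc2O)C=C(C)C[C@@H]1c3ccc(O[Si](C)(C)C(C)(C)C)cc3O[Si](C)(C)C(C)(C)C | intermediate
17 | (1R,2S,6S)-6-[2,4-bis(TBSO)phenyl]-2-(2,6-dihydroxy-3-iodophenyl)-N-methoxy-N,4-dimethylcyclohex-3-ene-1-carboxamide | CON(C)C(=O)[C@H]1[C@@H](c2c(O)ccc(I)c2O)C=C(C)C[C@@H]1c3ccc(O[Si](C)(C)C(C)(C)C)cc3O[Si](C)(C)C(C)(C)C | intermediate
18 | (1R,2S,6S)-2-[2,6-bis(TBSO)-3-iodophenyl]-6-[2,4-bis(TBSO)phenyl]-N-methoxy-N,4-dimethylcyclohex-3-ene-1-carboxamide | CON(C)C(=O)[C@H]1[C@@H](c2c(O[Si](C)(C)C(C)(C)C)ccc(I)c2O[Si](C)(C)C(C)(C)C)C=C(C)C[C@@H]1c3ccc(O[Si](C)(C)C(C)(C)C)cc3O[Si](C)(C)C(C)(C)C | intermediate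
19 | (1R,2S,6S)-2-[2,6-bis(TBSO)-3-(1-ethoxyethenyl)phenyl]-6-[2,4-bis(TBSO)phenyl]-N-methoxy-N,4-dimethylcyclohex-3-ene-1-carboxamide | CON(C)C(=O)[C@H]1[C@@H](c2c(O[Si](C)(C)C(C)(C)C)ccc(C(=C)OCC)c2O[Si](C)(C)C(C)(C)C)C=C(C)C[C@@H]1c3ccc(O[Si](C)(C)C(C)(C)C)cc3O[Si](C)(C)C(C)(C)C | intermediate
20 | 5-bromobenzene-1,3-diol | Oc1cc(O)cc(Br)c1 | starting material
21 | 5-bromo-2-iodobenzene-1,3-diol | Oc1cc(Br)cc(O)c1I | intermediate
22 | 5-bromo-2-iodo-1,3-bis[(tert-butyldimethylsilyl)oxy]benzene | CC(C)(C)[Si](C)(C)Oc1cc(Br)cc(O[Si](C)(C)C(C)(C)C)c1I | intermediate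
23 | [4-bromo-2,6-bis(TBSO)phenyl]magnesium chloride | CC(C)(C)[Si](C)(C)Oc1cc(Br)cc(O[Si](C)(C)C(C)(C)C)c1[Mg]Cl | intermediate
24 | 5-bromo-2-(3-methylbut-2-en-1-yl)-1,3-bis[(tert-butyldimethylsilyl)oxy]benzene | CC(C)=CCc1c(O[Si](C)(C)C(C)(C)C)cc(Br)cc1O[Si](C)(C)C(C)(C)C | intermediate
25 | [3,5-bis(TBSO)-4-(3-methylbut-2-en-1-yl)phenyl]lithium | CC(C)=CCc1c(O[Si](C)(C)C(C)(C)C)cc([Li])cc1O[Si](C)(C)C(C)(C)C | intermediate
26 | lithium alkoxide of the N-methoxy-N-methyl hemiaminal formed from 25 and 19 (new carbon unassigned) | CC(C)=CCc1c(O[Si](C)(C)C(C)(C)C)cc(C(O[Li])(N(C)OC)[C@H]2[C@@H](c3c(O[Si](C)(C)C(C)(C)C)ccc(C(=C)OCC)c3O[Si](C)(C)C(C)(C)C)C=C(C)C[C@@H]2c4ccc(O[Si](C)(C)C(C)(C)C)cc4O[Si](C)(C)C(C)(C)C)cc1O[Si](C)(C)C(C)(C)C | intermediate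
27 | {(1R,2S,6S)-2-[2,6-bis(TBSO)-3-(1-ethoxyethenyl)phenyl]-6-[2,4-bis(TBSO)phenyl]-4-methylcyclohex-3-en-1-yl}[3,5-bis(TBSO)-4-(3-methylbut-2-en-1-yl)phenyl]methanone | CC(C)=CCc1c(O[Si](C)(C)C(C)(C)C)cc(C(=O)[C@H]2[C@@H](c3c(O[Si](C)(C)C(C)(C)C)ccc(C(=C)OCC)c3O[Si](C)(C)C(C)(C)C)C=C(C)C[C@@H]2c4ccc(O[Si](C)(C)C(C)(C)C)cc4O[Si](C)(C)C(C)(C)C)cc1O[Si](C)(C)C(C)(C)C | intermediate
28 | {(1R,2S,6S)-2-[3-acetyl-2,6-bis(TBSO)phenyl]-6-[2,4-bis(TBSO)phenyl]-4-methylcyclohex-3-en-1-yl}[3,5-bis(TBSO)-4-(3-methylbut-2-en-1-yl)phenyl]methanone | CC(C)=CCc1c(O[Si](C)(C)C(C)(C)C)cc(C(=O)[C@H]2[C@@H](c3c(O[Si](C)(C)C(C)(C)C)ccc(C(C)=O)c3O[Si](C)(C)C(C)(C)C)C=C(C)C[C@@H]2c4ccc(O[Si](C)(C)C(C)(C)C)cc4O[Si](C)(C)C(C)(C)C)cc1O[Si](C)(C)C(C)(C)C | intermediate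
29 | lithium enolate of the acetyl group of 28 | CC(C)=CCc1c(O[Si](C)(C)C(C)(C)C)cc(C(=O)[C@H]2[C@@H](c3c(O[Si](C)(C)C(C)(C)C)ccc(C(=C)O[Li])c3O[Si](C)(C)C(C)(C)C)C=C(C)C[C@@H]2c4ccc(O[Si](C)(C)C(C)(C)C)cc4O[Si](C)(C)C(C)(C)C)cc1O[Si](C)(C)C(C)(C)C | intermediate
30 | lithium aldolate of 28 and 5 (3-aryl-3-lithiooxypropanoyl on ring B; carbinol epimers) | CC(C)=CCc1c(O[Si](C)(C)C(C)(C)C)cc(C(=O)[C@H]2[C@@H](c3c(O[Si](C)(C)C(C)(C)C)ccc(C(=O)CC(O[Li])c5ccc(O[Si](C)(C)C(C)(C)C)cc5O[Si](C)(C)C(C)(C)C)c3O[Si](C)(C)C(C)(C)C)C=C(C)C[C@@H]2c4ccc(O[Si](C)(C)C(C)(C)C)cc4O[Si](C)(C)C(C)(C)C)cc1O[Si](C)(C)C(C)(C)C | intermediate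
31 | methanesulfonate of the aldol adduct (carbinol epimers) | CC(C)=CCc1c(O[Si](C)(C)C(C)(C)C)cc(C(=O)[C@H]2[C@@H](c3c(O[Si](C)(C)C(C)(C)C)ccc(C(=O)CC(OS(C)(=O)=O)c5ccc(O[Si](C)(C)C(C)(C)C)cc5O[Si](C)(C)C(C)(C)C)c3O[Si](C)(C)C(C)(C)C)C=C(C)C[C@@H]2c4ccc(O[Si](C)(C)C(C)(C)C)cc4O[Si](C)(C)C(C)(C)C)cc1O[Si](C)(C)C(C)(C)C | intermediate
32 | (E)-1-{3-[(1S,5S,6R)-6-[3,5-bis(TBSO)-4-(3-methylbut-2-en-1-yl)benzoyl]-5-[2,4-bis(TBSO)phenyl]-3-methylcyclohex-2-en-1-yl]-2,4-bis(TBSO)phenyl}-3-[2,4-bis(TBSO)phenyl]prop-2-en-1-one | CC(C)=CCc1c(O[Si](C)(C)C(C)(C)C)cc(C(=O)[C@H]2[C@@H](c3c(O[Si](C)(C)C(C)(C)C)ccc(C(=O)/C=C/c5ccc(O[Si](C)(C)C(C)(C)C)cc5O[Si](C)(C)C(C)(C)C)c3O[Si](C)(C)C(C)(C)C)C=C(C)C[C@@H]2c4ccc(O[Si](C)(C)C(C)(C)C)cc4O[Si](C)(C)C(C)(C)C)cc1O[Si](C)(C)C(C)(C)C | intermediate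
33 | kuwanon J, (E)-1-{3-[(1S,5S,6R)-6-[3,5-dihydroxy-4-(3-methylbut-2-en-1-yl)benzoyl]-5-(2,4-dihydroxyphenyl)-3-methylcyclohex-2-en-1-yl]-2,4-dihydroxyphenyl}-3-(2,4-dihydroxyphenyl)prop-2-en-1-one | CC(C)=CCc1c(O)cc(C(=O)[C@H]2[C@@H](c3c(O)ccc(C(=O)/C=C/c4ccc(O)cc4O)c3O)C=C(C)C[C@@H]2c2ccc(O)cc2O)cc1O | target

Total step count: 19. Longest linear sequence: 15 steps (steps 2–13 and 17–19, from 2,4-dihydroxybenzaldehyde 4).

Steps most likely to fail

Step 9. After ionisation of the hindered tertiary carbonate, the π-allyl palladium intermediate may lose a proton to give a diene, or the dione may be captured at oxygen or at the methyl-bearing terminus instead of C3. The fallback sets out from 10 and replaces the palladium chemistry by a carbamate-directed syn-SN2' substitution with an aryl cuprate. Compound 10 is converted with phenyl isocyanate into the N-phenylcarbamate F1. The carbamate nitrogen is deprotonated with n-BuLi and complexed with CuI, and [2,6-bis(methoxymethoxy)phenyl]lithium F2 (from 1,3-bis(methoxymethoxy)benzene and n-BuLi) is added. The mixed cuprate should deliver the aryl group to C3 on the face of the carbamate, with shift of the alkene to C1=C2, and give the ring B bis(methoxymethyl) ether F3. Dilute HCl in methanol at 0 °C, at a stage where no ketone is present and the aryl silyl ethers survive, removes the two acetals and returns to the route at 16, so step 10 is bypassed as well.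

Step 10. The second enolisation may stay incomplete, or DDQ may add to the silyloxy diene as a dienophile or oxidise the allylic and benzylic C–H bonds of ring C. The fallback sets out from 13 and uses enolate selenenylation and selenoxide elimination instead of hydride abstraction. The dione enol is silylated (t-BuMe2SiCl, Et3N) to the 3-silyloxy enone F4. Deprotonation at the α' CH2 with LiN(i-Pr)2 at −78 °C and PhSeBr gives the selenide F5. H2O2 and pyridine give the selenoxide F6, whose syn-elimination and tautomerisation give the mono-silylated resorcinol F7. Iodination (I2, NaHCO3) gives the iodophenol F8; an isomer iodinated para to the free hydroxyl group would converge on the same product. Silylation with t-BuMe2SiOTf and 2,6-lutidine returns to the route at 18.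

Step 4. The methyl group at C6 of the pyrone may slow the cycloaddition so much that polymerisation of the styrene and loss of CO2 from the adduct take over, or the endo preference may be low. The fallback sets out from 3 and uses a more reactive diene with a second activating bromine. N-Bromosuccinimide in acetonitrile brominates C5 and gives 3,5-dibromo-6-methyl-2H-pyran-2-one F9. Cycloaddition with 6 at lower temperature should give the racemic endo 4,7-dibromo lactone F10, which is resolved on the chiral phase to the (1S,4S,5R) enantiomer F11. Excess Bu3SnH with AIBN removes both the bridgehead and the vinylic bromine and returns to the route at 9.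

Further compounds
F1 | step 9 | (1S,4S,5S)-5-[2,4-bis(TBSO)phenyl]-4-[methoxy(methyl)carbamoyl]-1-methylcyclohex-2-en-1-yl N-phenylcarbamate | C[C@@]1(OC(=O)Nc2ccccc2)C=C[C@H](C(=O)N(C)OC)[C@@H](c3ccc(O[Si](C)(C)C(C)(C)C)cc3O[Si](C)(C)C(C)(C)C)C1
F2 | step 9 | [2,6-bis(methoxymethoxy)phenyl]lithium | [Li]c1c(OCOC)cccc1OCOC
F3 | step 9 | (1R,2S,6S)-2-[2,6-bis(methoxymethoxy)phenyl]-6-[2,4-bis(TBSO)phenyl]-N-methoxy-N,4-dimethylcyclohex-3-ene-1-carboxamide | CON(C)C(=O)[C@H]1[C@@H](c2c(OCOC)cccc2OCOC)C=C(C)C[C@@H]1c3ccc(O[Si](C)(C)C(C)(C)C)cc3O[Si](C)(C)C(C)(C)C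
F4 | step 10 | (1R,2S,6S)-6-[2,4-bis(TBSO)phenyl]-2-[2-(TBSO)-6-oxocyclohex-1-en-1-yl]-N-methoxy-N,4-dimethylcyclohex-3-ene-1-carboxamide | CON(C)C(=O)[C@H]1[C@@H](C2=C(O[Si](C)(C)C(C)(C)C)CCCC2=O)C=C(C)C[C@@H]1c3ccc(O[Si](C)(C)C(C)(C)C)cc3O[Si](C)(C)C(C)(C)C
F5 | step 10 | (1R,2S,6S)-6-[2,4-bis(TBSO)phenyl]-2-[2-(TBSO)-6-oxo-5-(phenylselanyl)cyclohex-1-en-1-yl]-N-methoxy-N,4-dimethylcyclohex-3-ene-1-carboxamide (epimers at the selenium-bearing carbon) | CON(C)C(=O)[C@H]1[C@@H](C2=C(O[Si](C)(C)C(C)(C)C)CCC([Se]c4ccccc4)C2=O)C=C(C)C[C@@H]1c3ccc(O[Si](C)(C)C(C)(C)C)cc3O[Si](C)(C)C(C)(C)C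
F6 | step 10 | selenoxide of F5, 5-(benzeneseleninyl) compound | CON(C)C(=O)[C@H]1[C@@H](C2=C(O[Si](C)(C)C(C)(C)C)CCC([Se](=O)c4ccccc4)C2=O)C=C(C)C[C@@H]1c3ccc(O[Si](C)(C)C(C)(C)C)cc3O[Si](C)(C)C(C)(C)C
F7 | step 10 | (1R,2S,6S)-6-[2,4-bis(TBSO)phenyl]-2-[2-hydroxy-6-(TBSO)phenyl]-N-methoxy-N,4-dimethylcyclohex-3-ene-1-carboxamide | CON(C)C(=O)[C@H]1[C@@H](c2c(O[Si](C)(C)C(C)(C)C)cccc2O)C=C(C)C[C@@H]1c3ccc(O[Si](C)(C)C(C)(C)C)cc3O[Si](C)(C)C(C)(C)C
F8 | step 10 | (1R,2S,6S)-6-[2,4-bis(TBSO)phenyl]-2-[2-hydroxy-3-iodo-6-(TBSO)phenyl]-N-methoxy-N,4-dimethylcyclohex-3-ene-1-carboxamide | CON(C)C(=O)[C@H]1[C@@H](c2c(O[Si](C)(C)C(C)(C)C)ccc(I)c2O)C=C(C)C[C@@H]1c3ccc(O[Si](C)(C)C(C)(C)C)cc3O[Si](C)(C)C(C)(C)C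
F9 | step 4 | 3,5-dibromo-6-methyl-2H-pyran-2-one | CC1=C(Br)C=C(Br)C(=O)O1
F10 | step 4 | rac-(1S,4S,5R)-5-[2,4-bis(TBSO)phenyl]-4,7-dibromo-1-methyl-2-oxabicyclo[2.2.2]oct-7-en-3-one (endo; racemate, one enantiomer drawn) | C[C@]12C(Br)=C[C@](Br)(C(=O)O1)[C@@H](c3ccc(O[Si](C)(C)C(C)(C)C)cc3O[Si](C)(C)C(C)(C)C)C2
F11 | step 4 | (1S,4S,5R)-5-[2,4-bis(TBSO)phenyl]-4,7-dibromo-1-methyl-2-oxabicyclo[2.2.2]oct-7-en-3-one | C[C@]12C(Br)=C[C@](Br)(C(=O)O1)[C@@H](c3ccc(O[Si](C)(C)C(C)(C)C)cc3O[Si](C)(C)C(C)(C)C)C2
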